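## Retrosynthetic overview

Positions use eremophilane numbering: C1 (OAc), C4 (CHMe), C5 (quaternary CMe), C7 (isopropenyl), C8 (angelate), C9 (C=O), C10 (ring-fusion CH).

1. Target 21 ⇐ angeloylation of the 8α-alcohol 17 ⇐ enolate hydroxylation at C8 of trans-decalone 15.
2. Key disconnection, ring B (formed last): the C2–C3 bond of 15, by 6-endo radical cyclisation of a β-acetoxyalkyl radical onto an isopropenyl group on C5; the chain-ending hydrogen-atom transfer sets C4.
3. Radical precursor 12 ⇐ one-flask conjugate addition of isopropenyl to enone 7 (sets C5) and anti-aldol capture of the enolate by chloroacetaldehyde (sets C10 and C1).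
4. Ring A (formed first): (5S)-7 ⇐ amine-catalysed desymmetrising aldol condensation of achiral 1,5-diketone 6 ⇐ cuprate addition to enedione 3 ⇐ cross-metathesis of 1 with 2.

Assumption: chloroacetaldehyde (8) is used as the anhydrous monomer, freshly distilled from the commercial hydrate, and the cinchona primary amine in step 3 is the antipode that gives (5S)-7 (if the quinine-derived amine gives (5R)-7, its quinidine-derived pseudo-enantiomer is used).

## Route

Step 1
Reactants: 1 pent-4-en-2-one; 2 but-3-en-2-one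
Product: 3 (3E)-hept-3-ene-2,6-dione
Conditions: second-generation Hoveyda–Grubbs catalyst (C31H38Cl2N2ORu, 2 mol%), 1,4-benzoquinone (10 mol%), 2 (3 equiv), CH2Cl2, 40 °C; used at once
Reagents that add atoms: none
Why: Olefin cross-metathesis of the terminal alkene of 1 with the electron-poor enone 2 (which homodimerises slowly) gives the E cross-product, and benzoquinone suppresses double-bond migration.

Step 2
Reactants: 3 (3E)-hept-3-ene-2,6-dione; 4 (prop-1-en-2-yl)magnesium bromide
Product: 6 4-(prop-1-en-2-yl)heptane-2,6-dione, via silyl enol ether 5 (not isolated)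
Conditions: 4 (2.2 equiv), CuI (1.1 equiv), THF, −40 °C; Me3SiCl (2 equiv), then 3, −78 °C; 1 M HCl, 0 °C
Reagents that add atoms: none
Why: Chlorosilane-accelerated organocuprate conjugate addition to the enone outruns attack on the saturated ketone and deprotonation, the enolate is caught as 5, and acid work-up releases the diketone, which is achiral because its two acetonyl arms are identical.

Step 3
Reactants: 6 4-(prop-1-en-2-yl)heptane-2,6-dione
Product: 7 (5S)-3-methyl-5-(prop-1-en-2-yl)cyclohex-2-en-1-one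
Conditions: 9-amino-9-deoxy-epi-quinine (20 mol%), AcOH (60 mol%), toluene, −15 °C
Reagents that add atoms: none
Why: Primary-amine (enamine) catalysed desymmetrising intramolecular aldol condensation (Hajos–Parrish type, List conditions) differentiates the two enantiotopic acetonyl arms, so the catalyst sets C7 (5S in 7); about 90% ee is expected by analogy with 4-alkyl- and 4-aryl-heptane-2,6-diones.

Step 4
Reactants: 7 (5S)-3-methyl-5-(prop-1-en-2-yl)cyclohex-2-en-1-one; 4 (prop-1-en-2-yl)magnesium bromide; 8 chloroacetaldehyde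
Product: 10 (2S,3S,5S)-2-[(1R)-2-chloro-1-hydroxyethyl]-3-methyl-3,5-di(prop-1-en-2-yl)cyclohexan-1-one, via bromomagnesium enolate 9 (not isolated)
Conditions: 4 (2.4 equiv), CuI (1.2 equiv), THF/Me2S, −40 °C; 7, −40 °C, 1 h; 8 (2 equiv), −78 °C, 10 min; sat. aq. NH4Cl at −78 °C
Reagents that add atoms: none
Why: In this three-component conjugate addition–aldol reaction the cuprate adds axially and trans to the C7 isopropenyl group (sets C5, methyl cis to the C7 substituent), the enolate is attacked on the face anti to the newly axial isopropenyl group (sets C10), and the Zimmerman–Traxler chair of the ring (E)-enolate gives the anti-aldol (sets C1).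

Step 5
Reactants: 10 (2S,3S,5S)-2-[(1R)-2-chloro-1-hydroxyethyl]-3-methyl-3,5-di(prop-1-en-2-yl)cyclohexan-1-one; 11 acetic anhydride
Product: 12 (1R)-2-chloro-1-[(1S,2S,4S)-2-methyl-6-oxo-2,4-di(prop-1-en-2-yl)cyclohexyl]ethyl acetate
Conditions: 11 (3 equiv), pyridine, DMAP (5 mol%), CH2Cl2, 0 °C
Reagents that add atoms: none
Why: DMAP-catalysed O-acetylation at 0 °C is mild enough to avoid retro-aldol cleavage and elimination of the β-oxygen, and no stereocentre is touched.

Step 6
Reactants: 12 (1R)-2-chloro-1-[(1S,2S,4S)-2-methyl-6-oxo-2,4-di(prop-1-en-2-yl)cyclohexyl]ethyl acetate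
Product: 15 (1S,4S,4aR,6S,8aS)-4,4a-dimethyl-8-oxo-6-(prop-1-en-2-yl)decahydronaphthalen-1-yl acetate, via primary alkyl radical 13 (not isolated), via tertiary ring radical 14 (not isolated)
Conditions: (Me3Si)3SiH (1.5 equiv) and AIBN (0.3 equiv) added over 10 h, toluene (0.005 M), 90 °C
Reagents that add atoms: none
Why: In this silane-mediated reductive 6-endo-trig radical cyclisation the silyl radical abstracts chlorine, radical 13 attacks the CH2 end of the C5 isopropenyl group (5-exo closure would have to join two quaternary carbons) and forms the C2–C3 bond with the trans ring fusion already fixed by C5 and C10, and radical 14 takes hydrogen from the bulky silane axially, opposite the angular methyl, so the C4 methyl ends equatorial and cis to it.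

Step 7
Reactants: 15 (1S,4S,4aR,6S,8aS)-4,4a-dimethyl-8-oxo-6-(prop-1-en-2-yl)decahydronaphthalen-1-yl acetate
Product: 17 (1S,4S,4aR,6R,7R,8aS)-7-hydroxy-4,4a-dimethyl-8-oxo-6-(prop-1-en-2-yl)decahydronaphthalen-1-yl acetate, via sodium enolate 16 (not isolated)
Conditions: NaN(SiMe3)2 (1.1 equiv), THF, −78 °C, 30 min; 2-(phenylsulfonyl)-3-phenyloxaziridine (1.3 equiv), −78 °C; sat. aq. NH4Cl
Reagents that add atoms: 2-(phenylsulfonyl)-3-phenyloxaziridine, O=S(=O)(N1OC1c1ccccc1)c1ccccc1
Why: Kinetic deprotonation takes the C8 methylene and not the hindered ring-fusion CH, and Davis oxaziridine hydroxylation of the enolate delivers oxygen to the face of C8 anti to the adjacent 7β-isopropenyl group, giving the 8α-alcohol without touching the isopropenyl alkene.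

Step 8
Reactants: 17 (1S,4S,4aR,6R,7R,8aS)-7-hydroxy-4,4a-dimethyl-8-oxo-6-(prop-1-en-2-yl)decahydronaphthalen-1-yl acetate; 18 angelic acid
Product: 21 (1S,4S,4aR,6R,7R,8aS)-1-acetoxy-4,4a-dimethyl-8-oxo-6-(prop-1-en-2-yl)decahydronaphthalen-7-yl (2Z)-2-methylbut-2-enoate, via angeloyl chloride 19 (not isolated), via lithium alkoxide 20 (not isolated)
Conditions: 18, (COCl)2 (1.05 equiv), DMF (cat.), CH2Cl2, 0 °C, volatiles removed cold; 17, LiN(SiMe3)2 (1.05 equiv), THF, −78 °C; then 19 (1.5 equiv), −78 to −30 °C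
Reagents that add atoms: none
Why: O-acylation of the pre-formed lithium alkoxide with the acid chloride at low temperature needs no nucleophilic amine catalyst, so the Z alkene does not isomerise to the tiglate, C10 is not epimerised, the C1 acetate is not eliminated, and C8 keeps its configuration.

## Compound list

1 | pent-4-en-2-one | CC(=O)CC=C | starting material
2 | but-3-en-2-one | CC(=O)C=C | starting material
3 | (3E)-hept-3-ene-2,6-dione | CC(=O)/C=C/CC(C)=O | intermediate
4 | (prop-1-en-2-yl)magnesium bromide | C=C(C)[Mg]Br | starting material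
5 | 4-(prop-1-en-2-yl)-6-(trimethylsilyloxy)hept-5-en-2-one (racemic, enol ether geometry not defined) | CC(=O)CC(C(C)=C)C=C(C)O[Si](C)(C)C | intermediate
6 | 4-(prop-1-en-2-yl)heptane-2,6-dione (achiral) | CC(=O)CC(C(C)=C)CC(C)=O | intermediate
7 | (5S)-3-methyl-5-(prop-1-en-2-yl)cyclohex-2-en-1-one | C=C(C)[C@H]1CC(C)=CC(=O)C1 | intermediate
8 | chloroacetaldehyde | ClCC=O | starting material
9 | bromomagnesium (3S,5S)-3-methyl-3,5-di(prop-1-en-2-yl)cyclohex-1-en-1-olate | C=C(C)[C@H]1C[C@](C)(C(C)=C)C=C(O[Mg]Br)C1 | intermediate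
10 | (2S,3S,5S)-2-[(1R)-2-chloro-1-hydroxyethyl]-3-methyl-3,5-di(prop-1-en-2-yl)cyclohexan-1-one | C=C(C)[C@H]1C[C@](C)(C(C)=C)[C@H](C(=O)C1)[C@@H](O)CCl | intermediate
11 | acetic anhydride | CC(=O)OC(C)=O | starting material
12 | (1R)-2-chloro-1-[(1S,2S,4S)-2-methyl-6-oxo-2,4-di(prop-1-en-2-yl)cyclohexyl]ethyl acetate | C=C(C)[C@H]1C[C@](C)(C(C)=C)[C@H](C(=O)C1)[C@@H](OC(C)=O)CCl | intermediate
13 | (2S)-2-acetoxy-2-[(1S,2S,4S)-2-methyl-6-oxo-2,4-di(prop-1-en-2-yl)cyclohexyl]ethyl radical | C=C(C)[C@H]1C[C@](C)(C(C)=C)[C@H](C(=O)C1)[C@@H](OC(C)=O)[CH2] | intermediate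
14 | C4-centred tertiary radical of the closed decalin (other centres as in 15) | C=C(C)[C@H]1C[C@@]2(C)[C@H](C(=O)C1)[C@@H](OC(C)=O)CC[C]2C | intermediate
15 | (1S,4S,4aR,6S,8aS)-4,4a-dimethyl-8-oxo-6-(prop-1-en-2-yl)decahydronaphthalen-1-yl acetate (1α-acetoxy-10αH-eremophil-11-en-9-one) | C=C(C)[C@H]1C[C@@]2(C)[C@H](C(=O)C1)[C@@H](OC(C)=O)CC[C@@H]2C | intermediate
16 | sodium enolate of 15 (C8=C9) | C=C(C)[C@H]1C[C@@]2(C)[C@H](C(O[Na])=C1)[C@@H](OC(C)=O)CC[C@@H]2C | intermediate
17 | (1S,4S,4aR,6R,7R,8aS)-7-hydroxy-4,4a-dimethyl-8-oxo-6-(prop-1-en-2-yl)decahydronaphthalen-1-yl acetate | C=C(C)[C@H]1C[C@@]2(C)[C@H](C(=O)[C@@H]1O)[C@@H](OC(C)=O)CC[C@@H]2C | intermediate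
18 | angelic acid, (2Z)-2-methylbut-2-enoic acid | C/C=C(/C)C(=O)O | starting material
19 | angeloyl chloride, (2Z)-2-methylbut-2-enoyl chloride | C/C=C(/C)C(=O)Cl | intermediate
20 | lithium alkoxide of 17 | C=C(C)[C@H]1C[C@@]2(C)[C@H](C(=O)[C@@H]1O[Li])[C@@H](OC(C)=O)CC[C@@H]2C | intermediate
21 | (1S,4S,4aR,6R,7R,8aS)-1-acetoxy-4,4a-dimethyl-8-oxo-6-(prop-1-en-2-yl)decahydronaphthalen-7-yl (2Z)-2-methylbut-2-enoate (CNP0138236.2; 1α-acetoxy-8α-angeloyloxy-10αH-eremophil-11-en-9-one) | C=C(C)[C@H]1C[C@@]2(C)[C@H](C(=O)[C@@H]1OC(=O)/C(C)=C\C)[C@@H](OC(C)=O)CC[C@@H]2C | target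

## Step count and risks

Total step count: 8. Longest linear sequence: 8 steps (1 and 2 to 21).

The three steps most likely to fail are step 6, step 4 and step 7.

Step 6 is the weakest. The two side chains of 12 rest trans-diaxial and must reach a twist conformer before ring closure, so direct reduction of 13 can win; chlorine abstraction by the silyl radical is also slow. The fallback sets out from 12. The chloride is exchanged for iodide (NaI, butan-2-one, 80 °C) to give iodide F2. F2 is closed by iodine-atom-transfer cyclisation (Bu3SnSnBu3 10 mol%, sunlamp, benzene, 80 °C) to tertiary iodide F3; with no hydrogen donor present, radical 13 can only cyclise or revert to F2. A separate reduction of F3 with (Me3Si)3SiH and AIBN passes through the same radical 14 and comes back to the route at 15.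

Step 4 can fail through proton transfer to the enolisable, polymerisation-prone aldehyde 8, through epoxide closure of the aldolate, or through a low anti to syn ratio at C1. The fallback sets out from 7 and separates the two bond formations. The cuprate addition is run with Me3SiCl and the enolate is isolated as silyl enol ether F1. A Lewis-acid Mukaiyama aldol addition of F1 to 8 (BF3·OEt2, CH2Cl2, −78 °C; open transition state, attack still anti to the axial isopropenyl group) then comes back to the route at 10, with the C1 epimers separated if needed.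

Step 7 puts a strong base on a ketone that carries a β-acetoxy group and an epimerisable C10, so elimination of acetate, attack of the enolate on the acetate, or loss of the trans ring fusion are possible. The fallback sets out from 7 and brings the oxygen in before those groups exist. The cross-conjugated kinetic enolate of 7 (LDA, THF, −78 °C) is hydroxylated with the same oxaziridine, trans to the isopropenyl group, to give hydroxy enone F4, which is protected (Et3SiCl, imidazole) as silyl ether F5. The conditions of steps 4, 5 and 6 then give chlorohydrin F6, acetate F7 and decalin silyl ether F8 in turn. Removal of the silyl group (HF·pyridine, THF, 0 °C) comes back to the route at 17, at the cost of two extra steps.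

## Further compounds

F1 | step 4 | trimethyl{[(3S,5S)-3-methyl-3,5-di(prop-1-en-2-yl)cyclohex-1-en-1-yl]oxy}silane | C=C(C)[C@H]1C[C@](C)(C(C)=C)C=C(O[Si](C)(C)C)C1
F2 | step 6 | (1R)-2-iodo-1-[(1S,2S,4S)-2-methyl-6-oxo-2,4-di(prop-1-en-2-yl)cyclohexyl]ethyl acetate | C=C(C)[C@H]1C[C@](C)(C(C)=C)[C@H](C(=O)C1)[C@@H](OC(C)=O)CI
F3 | step 6 | 4-iodo-4,4a-dimethyl-8-oxo-6-(prop-1-en-2-yl)decahydronaphthalen-1-yl acetate (both C4 epimers, other centres as in 15) | C=C(C)[C@H]1C[C@@]2(C)[C@H](C(=O)C1)[C@@H](OC(C)=O)CCC2(C)I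
F4 | step 7 | (5R,6R)-6-hydroxy-3-methyl-5-(prop-1-en-2-yl)cyclohex-2-en-1-one | C=C(C)[C@H]1CC(C)=CC(=O)[C@@H]1O
F5 | step 7 | (5R,6R)-3-methyl-5-(prop-1-en-2-yl)-6-(triethylsilyloxy)cyclohex-2-en-1-one | C=C(C)[C@H]1CC(C)=CC(=O)[C@@H]1O[Si](CC)(CC)CC
F6 | step 7 | (2S,3S,5R,6R)-2-[(1R)-2-chloro-1-hydroxyethyl]-3-methyl-3,5-di(prop-1-en-2-yl)-6-(triethylsilyloxy)cyclohexan-1-one | C=C(C)[C@H]1C[C@](C)(C(C)=C)[C@H](C(=O)[C@@H]1O[Si](CC)(CC)CC)[C@@H](O)CCl
F7 | step 7 | (1R)-2-chloro-1-[(1S,2S,4R,5R)-2-methyl-6-oxo-2,4-di(prop-1-en-2-yl)-5-(triethylsilyloxy)cyclohexyl]ethyl acetate | C=C(C)[C@H]1C[C@](C)(C(C)=C)[C@H](C(=O)[C@@H]1O[Si](CC)(CC)CC)[C@@H](OC(C)=O)CCl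
F8 | step 7 | (1S,4S,4aR,6R,7R,8aS)-4,4a-dimethyl-8-oxo-6-(prop-1-en-2-yl)-7-(triethylsilyloxy)decahydronaphthalen-1-yl acetate | C=C(C)[C@H]1C[C@@]2(C)[C@H](C(=O)[C@@H]1O[Si](CC)(CC)CC)[C@@H](OC(C)=O)CC[C@@H]2C
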